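**Retrosynthetic overview**
- The dihydrofuran ring is the only ring built, and it is built last. Both stereocentres come from one catalytic asymmetric formal [4+1] annulation that forms C2–C3 and then O1–C2.
- The four-atom partner is an ortho-quinone methide (ring A, C3 and the 3,5-dioxygenated aryl), stored as a sulfone. The one-carbon partner is a guaiacyl nitromethane, with the nitro group as a traceless activating and leaving group.
- The sulfone comes from a ring A salicylaldehyde that already carries the stilbene, plus an aryl Grignard reagent from 5-bromoresorcinol.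
- The stilbene comes from a Heck reaction of 4-bromo-2,6-dihydroxybenzaldehyde with 4-vinylguaiacol. Starting from the 2,6-dioxygenated aldehyde fixes the attachment at the ring A carbon between the two oxygens.
- The arylnitromethane comes from palladium-catalysed nitromethylation of silylated 4-bromoguaiacol.

Assumption: the target is taken as drawn, (2R,3R) with the two aryl groups trans. The quinidine-derived squaramide is assumed to give the R centre at C3; if the first run gives the antipode, the quinine-derived pseudo-enantiomer is used instead.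

**Route**

Step 1
Reactants: 1 4-bromo-2,6-dimethoxybenzaldehyde
Product: 2 4-bromo-2,6-dihydroxybenzaldehyde
Conditions: BBr3 (3.5 equiv), CH2Cl2, −78 °C → rt; H2O
Reagents that add atoms: none
Why: Lewis-acid aryl methyl ether cleavage (BBr3 demethylation), in which bromide removes each methyl group by SN2 from the boron-complexed ether ortho to the carbonyl, leaving the aryl bromide and aldehyde intact.

Step 2
Reactants: 2 4-bromo-2,6-dihydroxybenzaldehyde; 3 2-methoxy-4-vinylphenol
Product: 4 2,6-dihydroxy-4-[(E)-2-(4-hydroxy-3-methoxyphenyl)ethenyl]benzaldehyde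
Conditions: Pd(OAc)2 (5 mol%), P(o-tol)3 (12 mol%), Et3N (4 equiv), BHT (cat.), DMF, 90 °C
Reagents that add atoms: none
Why: Mizoroki–Heck reaction, in which the C–Br bond para to the formyl group adds readily to palladium and syn-insertion/β-hydride elimination at the terminal vinyl carbon gives the (E)-stilbene before any stereocentre or silyl ether exists.

Step 3
Reactants: 4 2,6-dihydroxy-4-[(E)-2-(4-hydroxy-3-methoxyphenyl)ethenyl]benzaldehyde
Product: 5 2-(tert-butyldimethylsilyloxy)-6-hydroxy-4-[(E)-2-(4-(tert-butyldimethylsilyloxy)-3-methoxyphenyl)ethenyl]benzaldehyde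
Conditions: TBSCl (2.1 equiv), imidazole (4.5 equiv), DMF, 0 °C
Reagents that add atoms: tert-butyldimethylsilyl chloride (TBSCl), CC(C)(C)[Si](C)(C)Cl
Why: Chemoselective phenol silylation, in which the guaiacyl OH and one of the two equivalent salicyl OH groups react while the last OH is held back by its hydrogen bond to the formyl oxygen; this leaves one free ring A phenol for quinone methide formation and keeps that quinone methide neutral.

Step 4
Reactants: 6 5-bromobenzene-1,3-diol
Product: 7 1-bromo-3,5-bis(tert-butyldimethylsilyloxy)benzene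
Conditions: TBSCl (2.3 equiv), imidazole (5 equiv), DMF, rt
Reagents that add atoms: tert-butyldimethylsilyl chloride (TBSCl), CC(C)(C)[Si](C)(C)Cl
Why: Standard imidazole-mediated silylation of both phenols, which masks the acidic protons for Grignard formation and stops the resorcinol ring from attacking the quinone methide later.

Step 5
Reactants: 7 1-bromo-3,5-bis(tert-butyldimethylsilyloxy)benzene; 5 2-(tert-butyldimethylsilyloxy)-6-hydroxy-4-[(E)-2-(4-(tert-butyldimethylsilyloxy)-3-methoxyphenyl)ethenyl]benzaldehyde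
Product: 10 racemic 2-{[3,5-bis(tert-butyldimethylsilyloxy)phenyl](4-methylbenzenesulfonyl)methyl}-3-(tert-butyldimethylsilyloxy)-5-[(E)-2-(4-(tert-butyldimethylsilyloxy)-3-methoxyphenyl)ethenyl]phenol, via arylmagnesium bromide 8 (not isolated), via diarylmethanol 9 (not isolated)
Conditions: Mg (1.1 equiv to 7), I2 (cat.), THF, 50 °C; then 5 (0.4 equiv), THF, −20 → 0 °C; then TolSO2H (6 equiv), CH2Cl2, 0 °C → rt
Reagents that add atoms: p-toluenesulfinic acid (TolSO2H), Cc1ccc(cc1)S(=O)O
Why: Grignard 1,2-addition to the salicylaldehyde (one equivalent is spent on the free phenol) followed by acid-promoted SN1 substitution, in which sulfinate traps the ortho-hydroxybenzylic cation at sulfur to give a bench-stable quinone methide precursor; the new centre is left racemic because step 8 erases it.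

Step 6
Reactants: 11 4-bromo-2-methoxyphenol
Product: 12 (4-bromo-2-methoxyphenoxy)tri(propan-2-yl)silane
Conditions: TIPSCl (1.2 equiv), imidazole (2.5 equiv), DMF, rt
Reagents that add atoms: triisopropylsilyl chloride (TIPSCl), CC(C)[Si](Cl)(C(C)C)C(C)C
Why: Standard phenol silylation, with the bulky triisopropylsilyl ether chosen to survive the carbonate bases of steps 7 and 8 and to come off only with fluoride.

Step 7
Reactants: 12 (4-bromo-2-methoxyphenoxy)tri(propan-2-yl)silane; 13 nitromethane
Product: 14 [3-methoxy-4-(triisopropylsilyloxy)phenyl]nitromethane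
Conditions: Pd2(dba)3 (2.5 mol%), XPhos (6 mol%), Cs2CO3 (1.2 equiv), 13 (10 equiv), 3 Å MS, 1,4-dioxane, 50 °C; aq NH4Cl
Reagents that add atoms: none
Why: Palladium-catalysed cross-coupling of an aryl bromide with nitromethane (nitronate α-arylation of the enolate-arylation type), with excess nitromethane suppressing diarylation.

Step 8
Reactants: 10 racemic sulfone from step 5; 14 [3-methoxy-4-(triisopropylsilyloxy)phenyl]nitromethane
Product: 18 (2R,3R)-3-(3,5-dihydroxyphenyl)-2-(4-hydroxy-3-methoxyphenyl)-6-[(E)-2-(4-hydroxy-3-methoxyphenyl)ethenyl]-2,3-dihydro-1-benzofuran-4-ol (target), via ortho-quinone methide 15 (not isolated), via nitro Michael adduct 16 (not isolated), via para-quinone methide 17 (not isolated)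
Conditions: 14 (1.3 equiv), quinidine-derived 3,5-bis(trifluoromethyl)phenyl squaramide catalyst (10 mol%), Na2CO3 (1.2 equiv, aq), toluene, 0 °C; then AcOH (8 equiv), TBAF (8 equiv), THF, 0 → 40 °C
Reagents that add atoms: none
Why: Proposed new method: an arylnitromethane serves as a benzylidene 1,1-dipole in a catalytic asymmetric formal [4+1] annulation — carbonate unmasks the neutral ortho-quinone methide 15 from sulfone 10, the squaramide/quinuclidinium catalyst binds the nitronate of 14 and the quinone methide carbonyl and directs C–C bond formation to one face (sets C3 as R; the nitro-bearing carbon of 16 need not be controlled), then fluoride frees the para-phenoxide, which expels nitrite by 1,6-elimination (vinylogous E1cB) to give para-quinone methide 17, and the neighbouring ring A phenol closes the ring by 5-exo oxa-1,6-addition with the two aryl groups trans (reversible, hence thermodynamic; sets C2 as R) while the remaining silyl ethers are cleaved; the closest known reactions are squaramide-catalysed Michael additions of carbon acids to ortho-quinone methides made in situ from 2-(1-tosylalkyl)phenols, aza-Henry additions of arylnitromethanes, sulfur-ylide [4+1] annulations of ortho-quinone methides and the biomimetic para-quinone methide closure to trans-2-aryl-2,3-dihydrobenzofurans.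

**Compound list**

1 | 4-bromo-2,6-dimethoxybenzaldehyde | COc1cc(Br)cc(OC)c1C=O | starting material
2 | 4-bromo-2,6-dihydroxybenzaldehyde | Oc1cc(Br)cc(O)c1C=O | intermediate
3 | 2-methoxy-4-vinylphenol (4-vinylguaiacol) | C=Cc1ccc(O)c(OC)c1 | starting material
4 | 2,6-dihydroxy-4-[(E)-2-(4-hydroxy-3-methoxyphenyl)ethenyl]benzaldehyde | O=Cc1c(O)cc(/C=C/c2ccc(O)c(OC)c2)cc1O | intermediate
5 | 2-(tert-butyldimethylsilyloxy)-6-hydroxy-4-[(E)-2-(4-(tert-butyldimethylsilyloxy)-3-methoxyphenyl)ethenyl]benzaldehyde | O=Cc1c(O)cc(/C=C/c2ccc(O[Si](C)(C)C(C)(C)C)c(OC)c2)cc1O[Si](C)(C)C(C)(C)C | intermediate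
6 | 5-bromobenzene-1,3-diol (5-bromoresorcinol) | Oc1cc(O)cc(Br)c1 | starting material
7 | 1-bromo-3,5-bis(tert-butyldimethylsilyloxy)benzene | CC(C)(C)[Si](C)(C)Oc1cc(Br)cc(O[Si](C)(C)C(C)(C)C)c1 | intermediate
8 | [3,5-bis(tert-butyldimethylsilyloxy)phenyl]magnesium bromide | CC(C)(C)[Si](C)(C)Oc1cc([Mg]Br)cc(O[Si](C)(C)C(C)(C)C)c1 | intermediate
9 | racemic [3,5-bis(tert-butyldimethylsilyloxy)phenyl]{2-(tert-butyldimethylsilyloxy)-6-hydroxy-4-[(E)-2-(4-(tert-butyldimethylsilyloxy)-3-methoxyphenyl)ethenyl]phenyl}methanol | OC(c1cc(O[Si](C)(C)C(C)(C)C)cc(O[Si](C)(C)C(C)(C)C)c1)c1c(O)cc(/C=C/c2ccc(O[Si](C)(C)C(C)(C)C)c(OC)c2)cc1O[Si](C)(C)C(C)(C)C | intermediate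
10 | racemic 2-{[3,5-bis(tert-butyldimethylsilyloxy)phenyl](4-methylbenzenesulfonyl)methyl}-3-(tert-butyldimethylsilyloxy)-5-[(E)-2-(4-(tert-butyldimethylsilyloxy)-3-methoxyphenyl)ethenyl]phenol | Cc1ccc(cc1)S(=O)(=O)C(c1cc(O[Si](C)(C)C(C)(C)C)cc(O[Si](C)(C)C(C)(C)C)c1)c1c(O)cc(/C=C/c2ccc(O[Si](C)(C)C(C)(C)C)c(OC)c2)cc1O[Si](C)(C)C(C)(C)C | intermediate
11 | 4-bromo-2-methoxyphenol | COc1cc(Br)ccc1O | starting material
12 | (4-bromo-2-methoxyphenoxy)tri(propan-2-yl)silane | COc1cc(Br)ccc1O[Si](C(C)C)(C(C)C)C(C)C | intermediate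
13 | nitromethane | C[N+](=O)[O-] | starting material
14 | [3-methoxy-4-(triisopropylsilyloxy)phenyl]nitromethane | COc1cc(C[N+](=O)[O-])ccc1O[Si](C(C)C)(C(C)C)C(C)C | intermediate
15 | 6-{[3,5-bis(tert-butyldimethylsilyloxy)phenyl]methylidene}-5-(tert-butyldimethylsilyloxy)-3-[(E)-2-(4-(tert-butyldimethylsilyloxy)-3-methoxyphenyl)ethenyl]cyclohexa-2,4-dien-1-one (ortho-quinone methide, methylidene geometry not fixed) | O=C1C=C(/C=C/c2ccc(O[Si](C)(C)C(C)(C)C)c(OC)c2)C=C(O[Si](C)(C)C(C)(C)C)C1=Cc1cc(O[Si](C)(C)C(C)(C)C)cc(O[Si](C)(C)C(C)(C)C)c1 | intermediate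
16 | 2-{(1R)-1-[3,5-bis(tert-butyldimethylsilyloxy)phenyl]-2-[3-methoxy-4-(triisopropylsilyloxy)phenyl]-2-nitroethyl}-3-(tert-butyldimethylsilyloxy)-5-[(E)-2-(4-(tert-butyldimethylsilyloxy)-3-methoxyphenyl)ethenyl]phenol (both epimers at the nitro carbon) | [O-][N+](=O)C(c1ccc(O[Si](C(C)C)(C(C)C)C(C)C)c(OC)c1)[C@H](c1cc(O[Si](C)(C)C(C)(C)C)cc(O[Si](C)(C)C(C)(C)C)c1)c1c(O)cc(/C=C/c2ccc(O[Si](C)(C)C(C)(C)C)c(OC)c2)cc1O[Si](C)(C)C(C)(C)C | intermediate
17 | 4-{(2R)-2-(3,5-dihydroxyphenyl)-2-[2,6-dihydroxy-4-[(E)-2-(4-hydroxy-3-methoxyphenyl)ethenyl]phenyl]ethylidene}-2-methoxycyclohexa-2,5-dien-1-one (para-quinone methide, ethylidene geometry not fixed) | O=C1C=CC(=C[C@H](c2cc(O)cc(O)c2)c2c(O)cc(/C=C/c3ccc(O)c(OC)c3)cc2O)C=C1OC | intermediate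
18 | (2R,3R)-3-(3,5-dihydroxyphenyl)-2-(4-hydroxy-3-methoxyphenyl)-6-[(E)-2-(4-hydroxy-3-methoxyphenyl)ethenyl]-2,3-dihydro-1-benzofuran-4-ol | COc1cc(/C=C/c2cc(O)c3c(c2)O[C@@H](c2ccc(O)c(OC)c2)[C@@H]3c2cc(O)cc(O)c2)ccc1O | target

**Step count and risks**

Total step count: 8. Longest linear sequence: 5 steps (steps 1, 2, 3, 5, 8).

The three steps most likely to fail:

Step 8 (the proposed new annulation). Possible failures are a slow or poorly selective addition of the hindered nitronate to 15, retro-Michael loss of the nitronate from 16, and tautomerisation of 17 to the ring-opened triarylethene, which costs yield but not enantiopurity. The fallback uses known sulfur-ylide chemistry; it sets out from 10 and comes back at 18. Vanillyl alcohol is silylated on the phenol (NaH, TIPSCl, THF) to give [3-methoxy-4-(triisopropylsilyloxy)phenyl]methanol F3. Alcohol F3 is condensed with the known C2-symmetric sulfide (2R,5R)-2,5-dimethylthiolane (bought or prepared beforehand) and HBF4·OEt2 to give (2R,5R)-1-[3-methoxy-4-(triisopropylsilyloxy)benzyl]-2,5-dimethylthiolan-1-ium tetrafluoroborate F4. Treating 10 and F4 with Cs2CO3 in CH2Cl2 at −20 °C releases 15 and the semi-stabilised ylide, which combine in the established ylide/ortho-quinone methide [4+1] annulation (conjugate addition, then intramolecular SN2 by the phenoxide with loss of the sulfide). This gives the fully silylated (2R,3R)-trans-2,3-diaryl-2,3-dihydrobenzofuran F5, and TBAF/AcOH in THF then gives 18. Asymmetric induction in this fallback comes from a stoichiometric, recoverable chiral sulfide instead of a catalyst; the antipodal sulfide is used if the sense is opposite.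

Step 5 (Grignard addition and sulfone formation in one flask). Possible failures are silyl migration from the phenol to the magnesium alkoxide, sluggish addition to the hindered phenoxide-bearing aldehyde, and oligomerisation of the ionised carbinol before sulfinate capture. The fallback sets out from 7 and 5 and comes back at 9. Bromide 7 is converted (n-BuLi, THF, −78 °C; B(OiPr)3; aq NH4Cl) into [3,5-bis(tert-butyldimethylsilyloxy)phenyl]boronic acid F2. Boronic acid F2 adds to aldehyde 5 under neutral rhodium catalysis (Rh(acac)(CO)2, dppf, DME/H2O, 80 °C) to give carbinol 9 without a basic alkoxide and without a sacrificial equivalent of the aryl nucleophile. Carbinol 9 is then treated with TolSO2H as in step 5 to give 10.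

Step 2 (Heck reaction with two unprotected phenolic partners). Possible failures are thermal oligomerisation of 3 and catalyst inhibition by the phenoxides of 2. The fallback sets out from 3 and 2 and comes back at 4. Cross-metathesis of 3 with vinylboronic acid pinacol ester (second-generation Grubbs catalyst, CH2Cl2, 40 °C) gives 2-[(E)-2-(4-hydroxy-3-methoxyphenyl)ethenyl]-4,4,5,5-tetramethyl-1,3,2-dioxaborolane F1. Suzuki–Miyaura coupling of F1 with 2 (Pd(dppf)Cl2, K2CO3, 1,4-dioxane/H2O, 70 °C) then gives 4 with the (E)-geometry already fixed in the boronate.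

Further compounds
F1 | step 2 | 2-[(E)-2-(4-hydroxy-3-methoxyphenyl)ethenyl]-4,4,5,5-tetramethyl-1,3,2-dioxaborolane | COc1cc(/C=C/B2OC(C)(C)C(C)(C)O2)ccc1O
F2 | step 5 | [3,5-bis(tert-butyldimethylsilyloxy)phenyl]boronic acid | CC(C)(C)[Si](C)(C)Oc1cc(cc(O[Si](C)(C)C(C)(C)C)c1)B(O)O
F3 | step 8 | [3-methoxy-4-(triisopropylsilyloxy)phenyl]methanol | COc1cc(CO)ccc1O[Si](C(C)C)(C(C)C)C(C)C
F4 | step 8 | (2R,5R)-1-[3-methoxy-4-(triisopropylsilyloxy)benzyl]-2,5-dimethylthiolan-1-ium tetrafluoroborate | C[C@@H]1CC[C@@H](C)[S+]1Cc1ccc(O[Si](C(C)C)(C(C)C)C(C)C)c(OC)c1.F[B-](F)(F)F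
F5 | step 8 | (2R,3R)-3-[3,5-bis(tert-butyldimethylsilyloxy)phenyl]-4-(tert-butyldimethylsilyloxy)-6-[(E)-2-(4-(tert-butyldimethylsilyloxy)-3-methoxyphenyl)ethenyl]-2-[3-methoxy-4-(triisopropylsilyloxy)phenyl]-2,3-dihydro-1-benzofuran | COc1cc(/C=C/c2cc(O[Si](C)(C)C(C)(C)C)c3c(c2)O[C@@H](c2ccc(O[Si](C(C)C)(C(C)C)C(C)C)c(OC)c2)[C@@H]3c2cc(O[Si](C)(C)C(C)(C)C)cc(O[Si](C)(C)C(C)(C)C)c2)ccc1O[Si](C)(C)C(C)(C)C
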